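Atom labels follow isoflavone numbering (O1, C2, C3, C4, C4a, C5–C8, C8a; ring B C1'–C6'). Ring A is the benzo ring of the chromenone, ring C the pyranone, ring B the 3-aryl ring and ring D the dimethylpyran fused to ring B. Compound numbers 1–19 are those of the steps and of the compound list.

## The problem

Kanzonol T (19) is an achiral isoflavone: a chromen-4-one (rings A and C) with an aryl ring B at C3, and ring B is fused across C3'–C4' to a 2,2-dimethyl-2H-pyran (ring D). With no stereocenter in the target, the task is regiochemistry and functional-group tolerance. On ring A the 3-hydroxy-3-methylbutyl chain must sit at C6, between the C5 and C7 hydroxyls, and not at C8. On ring B the free hydroxyl must be at C2', flanked by the biaryl bond and by ring D. Three groups limit the reagents. The ring D double bond rules out hydrogenolysis, free halogen and strong Lewis acids. The tertiary carbinol lies ortho to two phenols and would eliminate or close to a dihydropyran in strong acid. The phloroglucinol-type ring A is easily over-substituted. The enabling feature is the C3–C4 bond: C4 is a carbonyl carbon on ring A and C3 carries ring B, so with C2=C3 hydrated the unit is an acyloin. C4 can then come from a ring A aldehyde used as an acyl anion, and C3 from a ring B aryl ketone, once the two are tied through the O1–C2 ether. The one stereocenter met on the way (C3 of the acyloin) disappears when C2=C3 is restored, so it controls nothing and needs no control.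

## Retrosynthesis

**19 from 18.** The four O–CH2OMe bonds are cut last. Methoxymethyl ethers direct the lithiation used below and survive base, fluoride, the carbene and SOCl2. Benzyl ethers would require hydrogenolysis, which ring D forbids, and methyl ethers would require boron halides, which neither ring D nor the carbinol survives. The forward step must be acetal methanolysis mild enough to spare the tertiary carbinol and the chromene.

**18 from 17.** The C2=C3 double bond is traced back to a C3 carbinol (retro-dehydration). This places the acyloin in view and costs one step. C3 has β-hydrogens only at C2, so elimination can go only one way. The chain carbinol must be masked at this stage, which is why it carries a methoxymethyl group in 18.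

**17 from 16.** The C3–C4 bond is cut, which opens ring C to keto aldehyde 16. Cutting C3–C1' instead (3-halochromone plus ring B boronate) would need a separately made ring B organometallic. Cutting at C2 (deoxybenzoin plus a one-carbon unit) would need a Friedel–Crafts or Hoesch acylation of an acid-sensitive ring A. The C3–C4 cut is intramolecular, catalytic and redox-neutral. The forward reaction asks a hindered, electron-rich aldehyde to act as donor towards an electron-rich aryl ketone without base-induced aldol closure.

**16 from 9 and 15.** The O1–C2 ether bond is cut to salicylaldehyde 9 and α-bromo ketone 15. This is the most convergent cut, dividing the molecule into a ring A half and a ring B/D half of similar size. The forward step is a phenol alkylation that must stop before the ketone enolate attacks the aldehyde.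

**9 from 8.** The formyl C–C bond (C4–C4a) is cut. Phenol 8 has a mirror plane through its hydroxyl-bearing carbon and the chain-bearing carbon, so its two ortho positions are identical. A reaction that formylates only ortho to a free phenol therefore fixes O1, C4 and the C6 chain in their correct relation with no isomer possible. Formylating a fully protected ring, or a ring with three free hydroxyls, would leave the two oxygens flanking the aldehyde indistinguishable.

**8 from 3 and 4, via 7 and 6.** The aryl–CH2 bond of the chain is cut to aryllithium 5, made from silyl ether 3, and 2,2-dimethyloxetane 4. The two methoxymethoxy groups direct lithiation to the carbon between them, and the bulky silyl ether on the third oxygen blocks the other sites. The oxetane delivers all five chain carbons with the tertiary carbinol in one C–C bond formation. Electrophilic prenylation of a phloroglucinol would give O/C and mono/bis mixtures and would still need hydration. Silyl ether 3 comes from phloroglucinol 1 through bis-ether 2.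

**15 from 10 and 11, via 13 and 12.** The C–Br bond and the ring B methoxymethyl ether are removed to chromene 12. Its pyran ring is cut at the O–C and aryl–CH bonds to 2,4-dihydroxyacetophenone 10 and 3-methylbut-2-enal 11. The acetyl group chelates the C2 hydroxyl, so the other hydroxyl closes the pyran, and closure occurs at the carbon between the two oxygens. That is the ring B/D pattern of the target. Bromination must go through enol ether 14 so that the chromene double bond is not touched.

## Roads not taken

**Alternative 1: ring A by benzannulation.** The cut removes C8–C8a, C7–C8, C5–C6 and C4a–C5, taking ring A apart into pyranonyl diazo ketone A2 and siloxyalkyne A3. In the forward step, irradiation of A2 would trigger a Wolff rearrangement to a pyranonyl ketene, which adds A3 in a [2+2] sense. Heating would open the cyclobutenone and reclose it by 6π electrocyclisation to phenol A1.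
- Merits: the polarity of the alkyne places the chain at C6, the free hydroxyl at C5 and the silyl ether at C7 in a single step. No symmetric intermediate is needed, and A1 already has C2=C3, so no dehydration follows. In convergence and in redox economy of the end-game this road is better than the chosen one.
- Weak points: A2 needs a 5-aryl-4-oxopyran-2-carboxylic acid, a cross-coupling to bring in ring B, and diazo ketone chemistry. A3 needs an ynolate homologation. The key step irradiates a molecule that holds a 2H-chromene, which opens photochemically to a quinone methide, and a 4-pyranone, which is itself photoactive.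
- Comparison: the chosen plan offers equal regiochemical certainty through the symmetry of 8. Both of its halves come from commodity aromatics in six steps or fewer, and its key step is catalytic, in the dark, near room temperature.

**Alternative 2: ring C by aryne annulation.** The cut removes O1–C8a and C4–C4a, giving silyl triflate A5 as the ring A aryne precursor and hydroxyacrylate A6 carrying ring B. In the forward step CsF would release the aryne. The enolate oxygen of A6 should add at C8a, remote from the C5 alkoxy group, and the C4a anion should then attack the ester to give the protected isoflavone A4, which is the same compound as 18.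
- Merits: the isoflavone oxidation level is reached directly, one step shorter at the end than the chosen plan. A5 could be made from phenol 8 of the present route.
- Weak points: the enolate of A6 is ambident, so C-arylation and insertion into its C–C bond compete with O-arylation. Regiocontrol rests only on the inductive effect of one alkoxy group on a pentasubstituted aryne. The aryl anion, wedged between two substituents, can be protonated before it acylates. Making A5 (halogenation, silyl migration, triflation) and the arylacetate behind A6 uses up the step saved.
- Comparison: the chosen benzoin is tethered, so there is one possible mode of union and no regiochemical question. It pays for this with the extra dehydration.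

**Alternative 3: cyclopropanol opening and oxidative closure.** The cut removes O1–C2 last, from cyclopropanol A8. In the forward step Pd(O2CCF3)2 (divalent palladium) under O2 would cleave the carbinol–CH2 bond to a palladium homoenolate, and β-hydride loss gives an α-methylene ketone. The ring A phenol adds to C2, and the isoflavanone is dehydrogenated to A7.
- Merits: C2 insertion, ring closure and oxidation happen in one flask. The chain carbinol can stay free, which saves a protection, and A7 needs only acetal removal. In protecting-group economy it is better than the chosen plan.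
- Weak points: cleavage of the other cyclopropane bond, towards the benzylic carbon, would lead to the flavone skeleton, and nothing in A8 enforces the choice. A free electron-rich phenol and the chromene alkene are exposed to an oxidising palladium system. A8 itself needs a titanium-mediated cyclopropanation of a doubly ortho-substituted benzoate, or a deoxybenzoin that could be converted to the isoflavone more directly.
- Comparison: in the chosen plan the phenacyl unit fixes ring B on C3 before ring C closes, and no oxidant is used in the presence of the chromene.

Key step: step 11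

Assumption: anhydrous phloroglucinol, 2,2-dimethyloxetane, chloromethyl methyl ether and the triazolium salt of step 11 are taken as purchasable; the carbinol centre C3 of 17 is deliberately formed racemic because step 12 removes it.

## Route

Step 1
Reactants: 1 phloroglucinol
Product: 2 3,5-bis(methoxymethoxy)phenol
Conditions: MOMCl (2 equiv), i-Pr2NEt, THF/CH2Cl2, 0 °C → rt; chromatography
Reagents that add atoms: chloromethyl methyl ether, COCCl
Why: Phenol O-alkylation (methoxymethyl protection); two equivalents should make the bis-ether the main component of a statistical mixture, from which mono- and tris-ethers are separated. The remaining hydroxyl is the oxygen that later becomes O1.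

Step 2
Reactants: 2 3,5-bis(methoxymethoxy)phenol
Product: 3 [3,5-bis(methoxymethoxy)phenoxy]triisopropylsilane
Conditions: i-Pr3SiCl, imidazole, DMF, rt
Reagents that add atoms: chlorotriisopropylsilane, CC(C)[Si](Cl)(C(C)C)C(C)C
Why: Standard silylation of a phenol; the bulky silyl ether resists n-BuLi and shields its two neighbouring ring positions, leaving only the site between the acetal oxygens open to metalation.

Step 3
Reactants: 3 [3,5-bis(methoxymethoxy)phenoxy]triisopropylsilane; 4 2,2-dimethyloxetane
Product: 6 4-[2,6-bis(methoxymethoxy)-4-(triisopropylsilyloxy)phenyl]-2-methylbutan-2-ol, via the aryllithium 5 (not isolated)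
Conditions: n-BuLi, THF, 0 °C; then 4, BF3·OEt2, −78 °C; aq NaHCO3
Reagents that add atoms: none
Why: Directed ortho-metalation between two methoxymethoxy groups, then BF3-assisted SN2 opening of the oxetane at its unsubstituted CH2 carbon by the aryllithium. This installs the whole 3-hydroxy-3-methylbutyl chain on the future C6 in one C–C bond formation.

Step 4
Reactants: 6 4-[2,6-bis(methoxymethoxy)-4-(triisopropylsilyloxy)phenyl]-2-methylbutan-2-ol
Product: 7 triisopropyl{3,5-bis(methoxymethoxy)-4-[3-(methoxymethoxy)-3-methylbutyl]phenoxy}silane
Conditions: MOMCl, i-Pr2NEt, Bu4NI (cat.), CH2Cl2, 40 °C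
Reagents that add atoms: chloromethyl methyl ether, COCCl
Why: Methoxymethylation of a tertiary alcohol under forcing amine-base conditions; the mask is needed so that SOCl2 in step 12 meets only the C3 carbinol, and it leaves with the aryl acetals in step 13.

Step 5
Reactants: 7 triisopropyl{3,5-bis(methoxymethoxy)-4-[3-(methoxymethoxy)-3-methylbutyl]phenoxy}silane
Product: 8 3,5-bis(methoxymethoxy)-4-[3-(methoxymethoxy)-3-methylbutyl]phenol
Conditions: Bu4NF, THF, 0 °C; H2O
Reagents that add atoms: none
Why: Fluoride cleavage of an aryl silyl ether, to which the acetals are inert; the phenol obtained has a mirror plane through C1 and C4, so its two ortho positions are equivalent.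

Step 6
Reactants: 8 3,5-bis(methoxymethoxy)-4-[3-(methoxymethoxy)-3-methylbutyl]phenol
Product: 9 6-hydroxy-2,4-bis(methoxymethoxy)-3-[3-(methoxymethoxy)-3-methylbutyl]benzaldehyde
Conditions: MgCl2, Et3N, (CH2O)n, THF, reflux
Reagents that add atoms: paraformaldehyde (as formaldehyde), C=O
Why: Magnesium-mediated ortho-formylation of a phenol: the magnesium phenoxide delivers formaldehyde to the ortho carbon and a second formaldehyde oxidises the salicyl alkoxide by hydride transfer. Reaction occurs only next to the free hydroxyl, and the symmetry of 8 makes the product a single regioisomer with the chain between the two acetal oxygens.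

Step 7
Reactants: 10 2,4-dihydroxyacetophenone; 11 3-methylbut-2-enal
Product: 12 1-(5-hydroxy-2,2-dimethyl-2H-chromen-6-yl)ethanone
Conditions: pyridine, 140 °C, sealed tube
Reagents that add atoms: none
Why: Base-mediated chromene annulation of a resorcinol with an enal: C-alkylation at the carbon between the two oxygens, dehydration and oxa-6π electrocyclisation. The acetyl-chelated hydroxyl stays free and the other hydroxyl becomes the pyran oxygen, which is the ring B/D pattern of the target.

Step 8
Reactants: 12 1-(5-hydroxy-2,2-dimethyl-2H-chromen-6-yl)ethanone
Product: 13 1-[5-(methoxymethoxy)-2,2-dimethyl-2H-chromen-6-yl]ethanone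
Conditions: NaH, MOMCl, DMF, 0 °C → rt
Reagents that add atoms: chloromethyl methyl ether, COCCl
Why: O-alkylation of the sodium phenoxide overcomes the hydrogen bond to the acetyl group; the ether prevents the later α-bromo ketone from closing to a benzofuranone.

Step 9
Reactants: 13 1-[5-(methoxymethoxy)-2,2-dimethyl-2H-chromen-6-yl]ethanone
Product: 15 2-bromo-1-[5-(methoxymethoxy)-2,2-dimethyl-2H-chromen-6-yl]ethanone, via the silyl enol ether 14 (not isolated)
Conditions: LiN(SiMe3)2, THF, −78 °C, then Me3SiCl; NBS, THF, −78 → 0 °C
Reagents that add atoms: N-bromosuccinimide, O=C1CCC(=O)N1Br (chlorotrimethylsilane, C[Si](C)(C)Cl, leaves atoms only in intermediate 14)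
Why: α-Bromination of a methyl ketone through its silyl enol ether; the ketone has one enolisable site, and the enol ether is far more reactive towards NBS than the chromene double bond or ring B, which free bromine would attack.

Step 10
Reactants: 9 6-hydroxy-2,4-bis(methoxymethoxy)-3-[3-(methoxymethoxy)-3-methylbutyl]benzaldehyde; 15 2-bromo-1-[5-(methoxymethoxy)-2,2-dimethyl-2H-chromen-6-yl]ethanone
Product: 16 2,4-bis(methoxymethoxy)-3-[3-(methoxymethoxy)-3-methylbutyl]-6-{2-[5-(methoxymethoxy)-2,2-dimethyl-2H-chromen-6-yl]-2-oxoethoxy}benzaldehyde
Conditions: K2CO3, DMF, 0 °C → rt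
Reagents that add atoms: none
Why: Williamson ether synthesis with a highly reactive α-halo ketone forms O1–C2; carbonate at or below room temperature should stop at the ether, before the ketone enolate can add to the aldehyde.

Step 11
Reactants: 16 2,4-bis(methoxymethoxy)-3-[3-(methoxymethoxy)-3-methylbutyl]-6-{2-[5-(methoxymethoxy)-2,2-dimethyl-2H-chromen-6-yl]-2-oxoethoxy}benzaldehyde
Product: 17 3-hydroxy-5,7-bis(methoxymethoxy)-6-[3-(methoxymethoxy)-3-methylbutyl]-3-[5-(methoxymethoxy)-2,2-dimethyl-2H-chromen-6-yl]-2,3-dihydro-4H-chromen-4-one (racemic)
Conditions: 2-(pentafluorophenyl)-6,7-dihydro-5H-pyrrolo[2,1-c][1,2,4]triazol-2-ium tetrafluoroborate (20 mol %), Et3N (20 mol %), toluene, 25 → 40 °C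
Reagents that add atoms: none
Why: The triazolium salt is deprotonated to its carbene, which adds to the formyl carbon of 16; proton transfer gives the Breslow intermediate, whose nucleophilic carbon (future C4) attacks the tethered ring B ketone carbon (future C3), and collapse of the adduct releases the carbene and leaves the C4 ketone and the C3 carbinol. The closest known reaction type is the N-heterocyclic-carbene-catalysed intramolecular crossed aldehyde–ketone benzoin reaction of 2-(2-oxoalkoxy)benzaldehydes, which gives 3-hydroxychroman-4-ones, 3-aryl cases from phenacyl ethers included. Ring C closes in the 6-exo-trig mode, the ketone C=O lying outside the forming O1–C2–C3–C4–C4a–C8a ring. C3 becomes a quaternary carbinol stereocenter; with an achiral catalyst it forms as the racemate and no control is sought, because step 12 makes C3 trigonal again. The step needs the aldehyde to be the donor and the ketone the acceptor, which the substrate secures: only the aldehyde can form a Breslow intermediate, and the intramolecular six-membered closure outruns aldehyde dimerisation. It also needs the carbene pathway to beat base-mediated aldol closure of the C2 enolate onto the aldehyde; the acidic N-pentafluorophenyl triazolium needs no more weak amine than there is azolium, so little free base remains, and the electron-rich aldehyde is a poor aldol acceptor. A small bicyclic triazolylidene is chosen because the formyl group sits between two ortho oxygens.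

Step 12
Reactants: 17 3-hydroxy-5,7-bis(methoxymethoxy)-6-[3-(methoxymethoxy)-3-methylbutyl]-3-[5-(methoxymethoxy)-2,2-dimethyl-2H-chromen-6-yl]-2,3-dihydro-4H-chromen-4-one (racemic)
Product: 18 5,7-bis(methoxymethoxy)-6-[3-(methoxymethoxy)-3-methylbutyl]-3-[5-(methoxymethoxy)-2,2-dimethyl-2H-chromen-6-yl]-4H-chromen-4-one
Conditions: SOCl2, pyridine, CH2Cl2, 0 °C → rt
Reagents that add atoms: none
Why: Dehydration of a tertiary benzylic alcohol with SOCl2/pyridine: O-sulfinylation turns the C3 oxygen into a leaving group and pyridine removes a C2 hydrogen. C2 holds the only β-hydrogens, so the double bond can form only at C2=C3, and conjugation in the pyranone drives it; pyridine buffers the HCl so the acetals and the chromene should survive.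

Step 13
Reactants: 18 5,7-bis(methoxymethoxy)-6-[3-(methoxymethoxy)-3-methylbutyl]-3-[5-(methoxymethoxy)-2,2-dimethyl-2H-chromen-6-yl]-4H-chromen-4-one
Product: 19 Kanzonol T, 5,7-dihydroxy-6-(3-hydroxy-3-methylbutyl)-3-(5-hydroxy-2,2-dimethyl-2H-chromen-6-yl)-4H-chromen-4-one
Conditions: 3 M aq HCl, MeOH, rt → 40 °C
Reagents that add atoms: none
Why: Acid-catalysed methanolysis of all four methoxymethyl acetals (transacetalisation to dimethoxymethane). Dilute acid at or below 40 °C is expected to stay below what ionises the tertiary carbinol or adds to the chromene, and the C5 ether, peri to the carbonyl, should leave first.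

## Compound list

1 | phloroglucinol | Oc1cc(O)cc(O)c1 | starting material
2 | 3,5-bis(methoxymethoxy)phenol | COCOc1cc(O)cc(OCOC)c1 | intermediate
3 | [3,5-bis(methoxymethoxy)phenoxy]triisopropylsilane | COCOc1cc(OCOC)cc(O[Si](C(C)C)(C(C)C)C(C)C)c1 | intermediate
4 | 2,2-dimethyloxetane | CC1(C)CCO1 | starting material
5 | [2,6-bis(methoxymethoxy)-4-(triisopropylsilyloxy)phenyl]lithium | [Li]c1c(OCOC)cc(O[Si](C(C)C)(C(C)C)C(C)C)cc1OCOC | intermediate
6 | 4-[2,6-bis(methoxymethoxy)-4-(triisopropylsilyloxy)phenyl]-2-methylbutan-2-ol | CC(C)(O)CCc1c(OCOC)cc(O[Si](C(C)C)(C(C)C)C(C)C)cc1OCOC | intermediate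
7 | triisopropyl{3,5-bis(methoxymethoxy)-4-[3-(methoxymethoxy)-3-methylbutyl]phenoxy}silane | COCOC(C)(C)CCc1c(OCOC)cc(O[Si](C(C)C)(C(C)C)C(C)C)cc1OCOC | intermediate
8 | 3,5-bis(methoxymethoxy)-4-[3-(methoxymethoxy)-3-methylbutyl]phenol | COCOC(C)(C)CCc1c(OCOC)cc(O)cc1OCOC | intermediate
9 | 6-hydroxy-2,4-bis(methoxymethoxy)-3-[3-(methoxymethoxy)-3-methylbutyl]benzaldehyde | O=Cc1c(O)cc(OCOC)c(CCC(C)(C)OCOC)c1OCOC | intermediate
10 | 2,4-dihydroxyacetophenone | CC(=O)c1ccc(O)cc1O | starting material
11 | 3-methylbut-2-enal | CC(C)=CC=O | starting material
12 | 1-(5-hydroxy-2,2-dimethyl-2H-chromen-6-yl)ethanone | CC(=O)c1ccc2c(c1O)C=CC(C)(C)O2 | intermediate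
13 | 1-[5-(methoxymethoxy)-2,2-dimethyl-2H-chromen-6-yl]ethanone | CC(=O)c1ccc2c(c1OCOC)C=CC(C)(C)O2 | intermediate
14 | {1-[5-(methoxymethoxy)-2,2-dimethyl-2H-chromen-6-yl]ethenyloxy}trimethylsilane | C=C(O[Si](C)(C)C)c1ccc2c(c1OCOC)C=CC(C)(C)O2 | intermediate
15 | 2-bromo-1-[5-(methoxymethoxy)-2,2-dimethyl-2H-chromen-6-yl]ethanone | O=C(CBr)c1ccc2c(c1OCOC)C=CC(C)(C)O2 | intermediate
16 | 2,4-bis(methoxymethoxy)-3-[3-(methoxymethoxy)-3-methylbutyl]-6-{2-[5-(methoxymethoxy)-2,2-dimethyl-2H-chromen-6-yl]-2-oxoethoxy}benzaldehyde | O=Cc1c(OCC(=O)c2ccc3c(c2OCOC)C=CC(C)(C)O3)cc(OCOC)c(CCC(C)(C)OCOC)c1OCOC | intermediate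
17 | 3-hydroxy-5,7-bis(methoxymethoxy)-6-[3-(methoxymethoxy)-3-methylbutyl]-3-[5-(methoxymethoxy)-2,2-dimethyl-2H-chromen-6-yl]-2,3-dihydro-4H-chromen-4-one (racemic) | O=C1c2c(OCOC)c(CCC(C)(C)OCOC)c(OCOC)cc2OCC1(O)c1ccc2c(c1OCOC)C=CC(C)(C)O2 | intermediate
18 | 5,7-bis(methoxymethoxy)-6-[3-(methoxymethoxy)-3-methylbutyl]-3-[5-(methoxymethoxy)-2,2-dimethyl-2H-chromen-6-yl]-4H-chromen-4-one | COCOC(C)(C)CCc1c(OCOC)cc2occ(-c3ccc4c(c3OCOC)C=CC(C)(C)O4)c(=O)c2c1OCOC | intermediate
19 | Kanzonol T, 5,7-dihydroxy-6-(3-hydroxy-3-methylbutyl)-3-(5-hydroxy-2,2-dimethyl-2H-chromen-6-yl)-4H-chromen-4-one | CC(C)(O)CCc1c(O)cc2occ(-c3ccc4c(c3O)C=CC(C)(C)O4)c(=O)c2c1O | target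

## Step count and least certain steps

Total: 13 steps. Longest linear sequence: 10 steps (steps 1–6, then 10–13, from phloroglucinol 1). The ring B/D branch (steps 7–9) is three steps.

**Step 11 (key step).** The most likely failure is slow or absent formation of the Breslow intermediate at an aldehyde that is electron-rich and flanked by two ortho oxygens. A second is enolisation of the ketone at C2 followed by aldol closure onto the aldehyde and dehydration to a five-membered ring, because the carbene is generated with base and the ring B ketone, also electron-rich and ortho-substituted, is a sluggish acceptor. A third is reversal of the benzoin addition on long reaction times.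
Fallback: the same C3–C4 bond is made reductively. Setting out from 16, SmI2 in THF at −78 °C without a proton source should effect ketyl–carbonyl (pinacol) cyclisation to 5,7-bis(methoxymethoxy)-6-[3-(methoxymethoxy)-3-methylbutyl]-3-[5-(methoxymethoxy)-2,2-dimethyl-2H-chromen-6-yl]-3,4-dihydro-2H-chromene-3,4-diol F1. The low temperature and the fast six-membered closure are meant to outrun reductive loss of the aryloxy group next to the ketone. Oxidation of the secondary benzylic carbinol of F1 with IBX in DMSO at 25 °C, which does not cleave 1,2-diols, returns to the route at 17.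

**Step 3.** BF3 may ionise the oxetane at its tertiary C–O bond (elimination or oligomerisation) faster than the hindered, doubly chelated aryllithium attacks the CH2 carbon. The aryllithium may also simply be protonated.
Fallback: setting out from 3 through aryllithium 5, transmetalation with CuBr·SMe2 and allylation with 1-bromo-3-methylbut-2-ene should give triisopropyl[3,5-bis(methoxymethoxy)-4-(3-methylbut-2-en-1-yl)phenoxy]silane F2. Markovnikov hydration of its trisubstituted alkene by Mukaiyama hydration (Co(acac)2, PhSiH3, O2, THF/i-PrOH, rt) returns to the route at 6.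

**Step 10.** Once the ether has formed, carbonate may enolise the new α-aryloxy ketone, and aldol addition to the neighbouring formyl group with dehydration would consume the product. The hydrogen-bonded phenol of 9 may also alkylate slowly, which lengthens the exposure.
Fallback: the ether is formed without added base. Setting out from 15, hydrolysis with HCO2Na in aqueous ethanol at 80 °C should give 2-hydroxy-1-[5-(methoxymethoxy)-2,2-dimethyl-2H-chromen-6-yl]ethanone F3. Mitsunobu coupling of F3 with phenol 9 (PPh3, diisopropyl azodicarboxylate, THF, 0 °C → rt) returns to the route at 16.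

**Step 12.** At the hindered tertiary C3, chloride capture or ionisation to a cation stabilised by the electron-rich ring B may compete with loss of the C2 hydrogen. Local HCl may also strip the C5 acetal.
Fallback: C3 is deoxygenated and the ring is then dehydrogenated. Setting out from 17, acetylation (Ac2O, DMAP, Et3N) should give 5,7-bis(methoxymethoxy)-6-[3-(methoxymethoxy)-3-methylbutyl]-3-[5-(methoxymethoxy)-2,2-dimethyl-2H-chromen-6-yl]-4-oxo-3,4-dihydro-2H-chromen-3-yl acetate F4. Reductive cleavage of the α-acetoxy ketone with SmI2 (THF/MeOH, −78 °C) should give racemic 5,7-bis(methoxymethoxy)-6-[3-(methoxymethoxy)-3-methylbutyl]-3-[5-(methoxymethoxy)-2,2-dimethyl-2H-chromen-6-yl]-2,3-dihydro-4H-chromen-4-one F5. Dehydrogenation of F5 with DDQ in dioxane at 80 °C returns to the route at 18.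

## Further compounds

F1 | step 11 | 5,7-bis(methoxymethoxy)-6-[3-(methoxymethoxy)-3-methylbutyl]-3-[5-(methoxymethoxy)-2,2-dimethyl-2H-chromen-6-yl]-3,4-dihydro-2H-chromene-3,4-diol (racemic, either diastereomer serves) | OC1c2c(OCOC)c(CCC(C)(C)OCOC)c(OCOC)cc2OCC1(O)c1ccc2c(c1OCOC)C=CC(C)(C)O2
F2 | step 3 | triisopropyl[3,5-bis(methoxymethoxy)-4-(3-methylbut-2-en-1-yl)phenoxy]silane | CC(C)=CCc1c(OCOC)cc(O[Si](C(C)C)(C(C)C)C(C)C)cc1OCOC
F3 | step 10 | 2-hydroxy-1-[5-(methoxymethoxy)-2,2-dimethyl-2H-chromen-6-yl]ethanone | O=C(CO)c1ccc2c(c1OCOC)C=CC(C)(C)O2
F4 | step 12 | 5,7-bis(methoxymethoxy)-6-[3-(methoxymethoxy)-3-methylbutyl]-3-[5-(methoxymethoxy)-2,2-dimethyl-2H-chromen-6-yl]-4-oxo-3,4-dihydro-2H-chromen-3-yl acetate (racemic) | CC(=O)OC1(COc2cc(OCOC)c(CCC(C)(C)OCOC)c(OCOC)c2C1=O)c1ccc2c(c1OCOC)C=CC(C)(C)O2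
F5 | step 12 | 5,7-bis(methoxymethoxy)-6-[3-(methoxymethoxy)-3-methylbutyl]-3-[5-(methoxymethoxy)-2,2-dimethyl-2H-chromen-6-yl]-2,3-dihydro-4H-chromen-4-one (racemic) | O=C1c2c(OCOC)c(CCC(C)(C)OCOC)c(OCOC)cc2OCC1c1ccc2c(c1OCOC)C=CC(C)(C)O2
A1 | alternative 1 | 5-hydroxy-6-[3-(methoxymethoxy)-3-methylbutyl]-3-[5-(methoxymethoxy)-2,2-dimethyl-2H-chromen-6-yl]-7-(triisopropylsilyloxy)-4H-chromen-4-one | CC(C)(OCOC)CCc1c(O[Si](C(C)C)(C(C)C)C(C)C)cc2occ(-c3ccc4c(c3OCOC)C=CC(C)(C)O4)c(=O)c2c1O
A2 | alternative 1 | 2-(2-diazoacetyl)-5-[5-(methoxymethoxy)-2,2-dimethyl-2H-chromen-6-yl]-4H-pyran-4-one | [N-]=[N+]=CC(=O)c1cc(=O)c(-c2ccc3c(c2OCOC)C=CC(C)(C)O3)co1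
A3 | alternative 1 | triisopropyl{[5-(methoxymethoxy)-5-methylhex-1-yn-1-yl]oxy}silane | COCOC(C)(C)CCC#CO[Si](C(C)C)(C(C)C)C(C)C
A4 | alternative 2 | 5,7-bis(methoxymethoxy)-6-[3-(methoxymethoxy)-3-methylbutyl]-3-[5-(methoxymethoxy)-2,2-dimethyl-2H-chromen-6-yl]-4H-chromen-4-one (identical with 18) | COCOC(C)(C)CCc1c(OCOC)cc2occ(-c3ccc4c(c3OCOC)C=CC(C)(C)O4)c(=O)c2c1OCOC
A5 | alternative 2 | 3,5-bis(methoxymethoxy)-4-[3-(methoxymethoxy)-3-methylbutyl]-2-(trimethylsilyl)phenyl trifluoromethanesulfonate | C[Si](C)(C)c1c(OS(=O)(=O)C(F)(F)F)cc(OCOC)c(CCC(C)(C)OCOC)c1OCOC
A6 | alternative 2 | methyl 3-hydroxy-2-[5-(methoxymethoxy)-2,2-dimethyl-2H-chromen-6-yl]prop-2-enoate | COC(=O)C(=CO)c1ccc2c(c1OCOC)C=CC(C)(C)O2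
A7 | alternative 3 | 6-(3-hydroxy-3-methylbutyl)-5,7-bis(methoxymethoxy)-3-[5-(methoxymethoxy)-2,2-dimethyl-2H-chromen-6-yl]-4H-chromen-4-one | CC(C)(O)CCc1c(OCOC)cc2occ(-c3ccc4c(c3OCOC)C=CC(C)(C)O4)c(=O)c2c1OCOC
A8 | alternative 3 | 1-[6-hydroxy-3-(3-hydroxy-3-methylbutyl)-2,4-bis(methoxymethoxy)phenyl]-2-[5-(methoxymethoxy)-2,2-dimethyl-2H-chromen-6-yl]cyclopropan-1-ol (racemic, relative configuration not specified) | OC1(CC1c1ccc2c(c1OCOC)C=CC(C)(C)O2)c1c(O)cc(OCOC)c(CCC(C)(C)O)c1OCOC
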